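## Analysis of the target

The target 15 is a flavanone: a benzo ring A fused to a dihydropyranone ring C (O1, C2, C3, C4, C4a, C8a), with a 2,4-dihydroxyphenyl ring B on C2. Ring A carries a free hydroxyl at C7 flanked by two 3-methylbut-2-enyl (prenyl) groups at C6 and C8, and has no oxygen at C5. The only stereocentre is C2, configured S. It is benzylic, bonded to O1 and β to the C4 carbonyl, so ring C can open by a retro-oxa-Michael reaction and close again with loss of configuration; base and the oxygen donors at C2' and C4' of ring B make this easier. The prenyl alkenes are sensitive to acid (the neighbouring C7 hydroxyl adds to give chromans), to electrophilic halogen and to hydrogenation, and three free phenols must be unveiled at the end. The synthesis is hard for three reasons: two prenyl groups and one carbon substituent must be placed on a resorcinol ring without regiochemical scatter, a labile stereocentre must be set as late as possible, and neither may use reagents that attack trisubstituted alkenes. The plan rests on one feature: C4 is a single carbonyl carbon bridging C4a of ring A and the two-carbon unit C3–C2 that bears ring B, and at the flavone oxidation level C2 is trigonal and prochiral. Ring C can therefore be assembled from an aryl iodide, carbon monoxide and an arylalkyne, and C2 made stereogenic afterwards by face-selective delivery of hydride.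

## Retrosynthetic reasoning

**15 back to 14.** Only the three O–CH2OMe bonds are cut. The last step is then a deprotection and no skeletal work remains once the stereocentre exists. Methoxymethyl ethers are chosen because they survive base, palladium catalysis and hydride, and fall to acid mild enough to be tried in the presence of prenyl groups.

**14 back to 12 (through 13), and 12 back to 11.** The C2–H bond is cut, which returns the flavanone to the flavone 12. In 12 there is no stereocentre to lose, so every forcing step can be run before C2 becomes stereogenic. The forward reaction must add hydride to C2 from one face under control of a chiral copper hydride catalyst and must leave the prenyl alkenes alone. Its first product is the silyl enol ether 13, which shields ring C from opening until work-up. A free C7 hydroxyl would quench the hydride and, as phenoxide, switch off the enone, so 12 is traced back to the free phenol 11 by one O-alkylation.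

**11 back to 4, 7 and 8.** Three bonds are cut at once: C4a–C4, C4–C3 and O1–C2. This is the natural place because C4 is one carbon and can come from carbon monoxide 8. The two remaining pieces, iodophenol 4 and alkyne 7, each carry one aromatic ring complete with its substituents. Cutting C2–C1' or C2–C3 instead would need a preformed chromone or an aldol partner and would split the work less evenly. The forward reaction has to couple 4, 8 and 7 to the ynone 9, add a secondary amine to give the enaminone 10, and close ring C in the 6-endo sense.

**4 back to 3, 2 and 1.** The prenyl groups are cut at their C=C bonds, which leaves the diallyl compound 3; cross-metathesis turns allyl into prenyl reliably. The two ring–allyl bonds of 3 are then traced to the O-allyl bonds of 2 by two Claisen rearrangements, and 2 to the commercial iodoresorcinol 1. Direct C-prenylation of a resorcinol is avoided because it scatters between oxygen and carbon and between mono- and polyalkylation. In 2 the iodine serves twice, as the handle for the key step and as a blocking group that leaves the future C6 and C8 as the only sites an allyl group can reach.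

**7 back to 6 and 5.** The terminal alkyne carbon is cut off, which leads to the aldehyde 6 by a one-carbon homologation, and 6 to the commercial aldehyde 5 by protection of both phenols.

## Alternatives that were turned down

**Alternative 1:** Petasis–Ferrier rearrangement of an enol acetal.

- *Disconnection:* the C2–C3 bond. The silyl-protected flavanone A1 would come from the 4-methylidene-1,3-benzodioxine A2, in which O1–C2 already exists and the future C3 is the exocyclic methylene carbon.
- *Forward key step:* a confined chiral Brønsted acid or a chiral Lewis acid ionises the acetal of A2 to an O1-aryl oxocarbenium ion and the C4 enol. The two recombine at carbon, forming C2–C3, ring C and the C2 stereocentre in one event.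
- *For it:* ring C and the stereocentre arrive together at the right oxidation level, with no flavone detour, no late reduction and no pressure vessel.
- *Against it:* the oxocarbenium ion is stabilised by two oxygen donors on ring B, so it is long-lived and loosely paired and hard for a chiral counter-anion to steer. The strong acid needed for ionisation meets two acid-sensitive prenyl alkenes and three aryl silyl ethers. A2 itself needs a diprenylated ring-A salicylic acid derivative, acetal formation with an electron-rich aldehyde and methylenation of an ester-type carbonyl. An enantioselective version on aryl-fused enol acetals is not established, so the key step would itself be new and would carry the stereochemistry.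
- *Comparison:* this alternative is stronger on step economy after ring formation. The chosen route offers a ring-forming step with secure precedent under basic conditions that prenyl groups tolerate. Its one unprecedented element is confined to a late reduction of a substrate that cannot racemise, and that reduction has a fallback.

**Alternative 2:** ring A as a cyclohexanedione, aromatised last.

- *Disconnection:* C4–C4a and O1–C8a. Ring A enters as the dione A4 and the stereocentre is carried in by the chiral amide A5.
- *Forward key step:* the dianion of A4 is acylated at the carbon that becomes C4a by A5. On acidic work-up the freed C2 hydroxyl condenses onto the C8a carbonyl to give the bicyclic dione A3. Ring A then has to be dehydrogenated to the phenol.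
- *For it:* the prenyl groups go in by enolate alkylation, with no aromatic regiochemistry to control. C2 comes from a thoroughly established class of asymmetric reaction. On certainty of enantiocontrol it is stronger than the chosen route.
- *Against it:* the stereocentre is made first and must then survive three threats. The first is a dianion acylation, where the β-silyloxy amide can eliminate. The second is an acidic condensation, where the C2–O bond next to a dioxygenated arene ionises easily. The third is an oxidative aromatisation in the presence of two prenyl groups and a base-sensitive β-aryloxy ketone. A3 is a diastereomer mixture until aromatised. Building ring A from scratch makes the sequence clearly longer.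
- *Comparison:* stronger on enantiocontrol and equal on prenyl regiocontrol, which the chosen route secures through the iodine-blocked Claisen rearrangement. The chosen route offers a bought aromatic ring A, fewer steps, and a stereocentre that is set after all forcing steps rather than before them.

**Alternative 3:** three-component o-quinone methide cycloaddition.

- *Disconnection:* O1–C2 and C3–C4. The components are the salicylaldehyde A7, the orthoester A9 and the styrene A8.
- *Forward key step:* under a chiral BINOL-derived phosphoric acid, A7 and A9 give a mixed acetal that ionises to a 4-methoxy o-quinone methide. This adds across A8 to give the cis-4-methoxyflavan A6 with C2 in the target configuration. The C4 ether must afterwards be converted into the ketone.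
- *For it:* it is convergent and catalytic, the stereocentre is set in the ring-forming step, and no carbon monoxide is needed. Acid-catalysed cycloadditions of o-quinone methides with styrenes are known, so its stereo-determining step stands on firmer ground than a copper hydride reduction of a flavone.
- *Against it:* C4 arrives at the wrong oxidation level with a stereocentre that is thrown away, and getting from benzylic ether to ketone costs at least two operations in the presence of prenyl groups and electron-rich rings. A8 is a very electron-rich styrene that oligomerises under acid and tends to react stepwise through a doubly donor-stabilised benzylic cation, which erodes both cis- and enantioselectivity. The prenyl alkenes of A7 are competing 2π partners. A7 needs its own formylation step.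
- *Comparison:* about equal in steps up to ring C, and stronger in convergence and in precedent for the asymmetric step. The chosen route delivers C4 directly as the carbonyl and keeps acid away from the prenyl groups until the last step.

Key step: step 6

## Remarks on the chemistry

- 4-Iodobenzene-1,3-diol (1) is taken from commerce.
- Where one reaction is run at two or three like groups in one flask, the partly converted compounds are not counted as separate intermediates.
- Step 8 is written with (S)-DTBM-SEGPHOS. The sense of induction for this substrate class must be fixed in a first run, and the (R)-ligand is used unchanged otherwise if hydride goes to the other face.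

## Route

**Step 1**
Reactants: 1 4-iodobenzene-1,3-diol
Product: 2 1-iodo-2,4-bis(prop-2-enyloxy)benzene
Conditions: allyl bromide, K2CO3, acetone, reflux
Reagents that add atoms: allyl bromide, C=CCBr
Why: Williamson ether synthesis at both phenols; K2CO3 in acetone should favour O- over C-alkylation, and the aryl iodide is inert.

**Step 2**
Reactants: 2 1-iodo-2,4-bis(prop-2-enyloxy)benzene
Product: 3 6-iodo-2,4-di(prop-2-enyl)benzene-1,3-diol
Conditions: PhNEt2, 195 °C, sealed vessel, argon
Reagents that add atoms: none
Why: Twofold aromatic Claisen rearrangement; each [3,3] shift delivers an allyl group from oxygen to an ortho carbon. The iodine blocks the third activated position, so the ether next to it can only reach the carbon between the two oxygens and the other ether the remaining ortho carbon; if the order is reversed, the doubly blocked ether should move on by a Cope shift to the same para carbon. The amine solvent buffers traces of acid that would cyclise the o-allylphenols.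

**Step 3**
Reactants: 3 6-iodo-2,4-di(prop-2-enyl)benzene-1,3-diol
Product: 4 6-iodo-2,4-bis(3-methylbut-2-enyl)benzene-1,3-diol
Conditions: 2-methylbut-2-ene (excess), RuCl2(=CHPh)(PCy3)(H2IMes) (second-generation Grubbs catalyst, 5 mol %), CH2Cl2, 40 °C, sealed tube
Reagents that add atoms: 2-methylbut-2-ene, CC=C(C)C
Why: Olefin cross-metathesis of both terminal alkenes with excess 2-methylbut-2-ene turns allyl into prenyl with loss of propene. The catalyst tolerates free phenols and the aryl iodide, and the trisubstituted product alkenes should not react further.

**Step 4**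
Reactants: 5 2,4-dihydroxybenzaldehyde
Product: 6 2,4-bis(methoxymethoxy)benzaldehyde
Conditions: MOMCl, i-Pr2NEt, CH2Cl2, 0 °C to reflux
Reagents that add atoms: chloromethyl methyl ether, COCCl
Why: Base-mediated O-alkylation of both phenols to methoxymethyl ethers; the chelated 2-hydroxyl needs excess reagent and warming.

**Step 5**
Reactants: 6 2,4-bis(methoxymethoxy)benzaldehyde
Product: 7 1-ethynyl-2,4-bis(methoxymethoxy)benzene
Conditions: dimethyl (1-diazo-2-oxopropyl)phosphonate, K2CO3, MeOH, rt
Reagents that add atoms: dimethyl (1-diazo-2-oxopropyl)phosphonate, CC(=O)C(=[N+]=[N-])P(=O)(OC)OC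
Why: Ohira–Bestmann variant of the Seyferth–Gilbert homologation. Methanolysis of the reagent frees the diazomethylphosphonate anion, which converts the aldehyde into the terminal alkyne through a vinylidene carbene; the carbonate base leaves the MOM ethers intact.

**Step 6**
Reactants: 4 6-iodo-2,4-bis(3-methylbut-2-enyl)benzene-1,3-diol; 7 1-ethynyl-2,4-bis(methoxymethoxy)benzene; 8 carbon monoxide
Product: 11 2-[2,4-bis(methoxymethoxy)phenyl]-7-hydroxy-6,8-bis(3-methylbut-2-enyl)-4H-chromen-4-one, via ynone 9 (not isolated), via enaminone 10 (not isolated)
Conditions: PdCl2(PPh3)2 (5 mol %), CO (20 bar), Et2NH, 120 °C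
Reagents that add atoms: none
Why: Zerovalent palladium, formed in the flask from PdCl2(PPh3)2, inserts into the C–I bond of 4; 8 inserts to give an aroylpalladium species, which couples with the amine-activated terminal alkyne 7 to give the ynone 9 (forming C4a–C4 and C4–C3). Diethylamine then adds to 9 in conjugate fashion to give the enaminone 10, and the hydroxyl ortho to the acyl group displaces the amine at the β-carbon, forming O1–C2. The closest known reaction type is the palladium-catalysed carbonylative Sonogashira coupling and cyclisation of 2-iodophenols with terminal alkynes to flavones in a secondary amine. Ring C closes in the 6-endo mode (6-endo-dig with respect to 9, realised as addition–elimination on 10). No stereocentre is formed. The step needs carbonylative rather than direct coupling, which the CO pressure and the ready acyl migration of an electron-rich aryl group should secure. It needs 6-endo rather than 5-exo closure, which the secondary amine steers by making C2 the electrophilic carbon of 10. Of the two phenols only the one ortho to the carbonyl can reach C2; the other sits para to it between two prenyl groups and should not compete as an acyl acceptor. The prenyl alkenes are trisubstituted and meta to the palladium-bearing carbon, so Heck closure is not to be expected, and the MOM ethers are inert to the base.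

**Step 7**
Reactants: 11 2-[2,4-bis(methoxymethoxy)phenyl]-7-hydroxy-6,8-bis(3-methylbut-2-enyl)-4H-chromen-4-one
Product: 12 2-[2,4-bis(methoxymethoxy)phenyl]-7-(methoxymethoxy)-6,8-bis(3-methylbut-2-enyl)-4H-chromen-4-one
Conditions: MOMCl, i-Pr2NEt, CH2Cl2, 0 °C to rt
Reagents that add atoms: chloromethyl methyl ether, COCCl
Why: O-alkylation of the only free hydroxyl, the acidic C7 phenol (a vinylogous acid). The cap is needed because a free C7–OH would consume hydride and, as phenoxide, deactivate the enone in step 8.

**Step 8**
Reactants: 12 2-[2,4-bis(methoxymethoxy)phenyl]-7-(methoxymethoxy)-6,8-bis(3-methylbut-2-enyl)-4H-chromen-4-one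
Product: 14 (2S)-2-[2,4-bis(methoxymethoxy)phenyl]-7-(methoxymethoxy)-6,8-bis(3-methylbut-2-enyl)-2,3-dihydro-4H-chromen-4-one, via silyl enol ether 13 (not isolated)
Conditions: Cu(OAc)2 (5 mol %), (S)-DTBM-SEGPHOS (5.5 mol %), (EtO)2MeSiH, toluene, 0 °C to rt; then AcOH, THF–H2O
Reagents that add atoms: none
Why: Proposed new method: the ligated copper hydride formed from Cu(OAc)2, the bisphosphine and the silane should add hydride to C2 of the vinylogous ester 12, the C2-symmetric pocket of the ligand telling the two faces apart by placing the twisted 2-aryl group in an open quadrant, so that C2 becomes S; the copper enolate is silylated by the silane to 13, which regenerates the hydride and protects ring C from β-elimination of the aryloxide until mild hydrolysis releases 14; the closest known reaction type is the copper hydride-catalysed asymmetric 1,4-reduction of β,β-disubstituted cyclic enones and of 2-alkylchromones, and isolated prenyl alkenes are not touched by this reagent.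

**Step 9**
Reactants: 14 (2S)-2-[2,4-bis(methoxymethoxy)phenyl]-7-(methoxymethoxy)-6,8-bis(3-methylbut-2-enyl)-2,3-dihydro-4H-chromen-4-one
Product: 15 (2S)-2-(2,4-dihydroxyphenyl)-7-hydroxy-6,8-bis(3-methylbut-2-enyl)-2,3-dihydro-4H-chromen-4-one
Conditions: HCl (ca. 1 M), MeOH, 25–40 °C
Reagents that add atoms: none
Why: Acid-catalysed transacetalisation to methanol removes the three MOM ethers. Dilute acid at moderate temperature is chosen so that the prenyl alkenes are not protonated and ring C is not opened, and C2 is not touched.

## Compound list

1 | 4-iodobenzene-1,3-diol | Oc1ccc(I)c(O)c1 | starting material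
2 | 1-iodo-2,4-bis(prop-2-enyloxy)benzene | C=CCOc1ccc(I)c(OCC=C)c1 | intermediate
3 | 6-iodo-2,4-di(prop-2-enyl)benzene-1,3-diol | C=CCc1cc(I)c(O)c(CC=C)c1O | intermediate
4 | 6-iodo-2,4-bis(3-methylbut-2-enyl)benzene-1,3-diol | CC(C)=CCc1cc(I)c(O)c(CC=C(C)C)c1O | intermediate
5 | 2,4-dihydroxybenzaldehyde | O=Cc1ccc(O)cc1O | starting material
6 | 2,4-bis(methoxymethoxy)benzaldehyde | COCOc1ccc(C=O)c(OCOC)c1 | intermediate
7 | 1-ethynyl-2,4-bis(methoxymethoxy)benzene | C#Cc1ccc(OCOC)cc1OCOC | intermediate
8 | carbon monoxide | [C-]#[O+] | starting material
9 | 3-[2,4-bis(methoxymethoxy)phenyl]-1-[2,4-dihydroxy-3,5-bis(3-methylbut-2-enyl)phenyl]prop-2-yn-1-one | CC(C)=CCc1cc(C(=O)C#Cc2ccc(OCOC)cc2OCOC)c(O)c(CC=C(C)C)c1O | intermediate (not isolated)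
10 | 3-[2,4-bis(methoxymethoxy)phenyl]-3-(diethylamino)-1-[2,4-dihydroxy-3,5-bis(3-methylbut-2-enyl)phenyl]prop-2-en-1-one (alkene geometry not fixed) | CCN(CC)C(=CC(=O)c1cc(CC=C(C)C)c(O)c(CC=C(C)C)c1O)c1ccc(OCOC)cc1OCOC | intermediate (not isolated)
11 | 2-[2,4-bis(methoxymethoxy)phenyl]-7-hydroxy-6,8-bis(3-methylbut-2-enyl)-4H-chromen-4-one | CC(C)=CCc1cc2c(c(CC=C(C)C)c1O)oc(-c1ccc(OCOC)cc1OCOC)cc2=O | intermediate
12 | 2-[2,4-bis(methoxymethoxy)phenyl]-7-(methoxymethoxy)-6,8-bis(3-methylbut-2-enyl)-4H-chromen-4-one | CC(C)=CCc1cc2c(c(CC=C(C)C)c1OCOC)oc(-c1ccc(OCOC)cc1OCOC)cc2=O | intermediate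
13 | (2S)-2-[2,4-bis(methoxymethoxy)phenyl]-4-[diethoxy(methyl)silyloxy]-7-(methoxymethoxy)-6,8-bis(3-methylbut-2-enyl)-2H-chromene | CC(C)=CCc1cc2c(c(CC=C(C)C)c1OCOC)O[C@H](c1ccc(OCOC)cc1OCOC)C=C2O[Si](C)(OCC)OCC | intermediate (not isolated)
14 | (2S)-2-[2,4-bis(methoxymethoxy)phenyl]-7-(methoxymethoxy)-6,8-bis(3-methylbut-2-enyl)-2,3-dihydro-4H-chromen-4-one | CC(C)=CCc1cc2c(c(CC=C(C)C)c1OCOC)O[C@H](c1ccc(OCOC)cc1OCOC)CC2=O | intermediate
15 | (2S)-2-(2,4-dihydroxyphenyl)-7-hydroxy-6,8-bis(3-methylbut-2-enyl)-2,3-dihydro-4H-chromen-4-one | CC(C)=CCc1cc2c(c(CC=C(C)C)c1O)O[C@H](c1ccc(O)cc1O)CC2=O | target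

## Step count and risk

Total step count: 9. Longest linear sequence: 7 steps (steps 1, 2, 3, 6, 7, 8 and 9, from 1); the alkyne branch (steps 4 and 5) joins at step 6.

**Step 8 (Proposed new method).**
- *What may go wrong:* hydride addition may be slow, because C2 of 12 is the β-carbon of a vinylogous ester that receives electron density from O1, from the C7 oxygen and from ring B. The two faces may be told apart poorly, because the ortho-substituted 2-aryl group is twisted out of the chromone plane. If warming is needed, the copper enolate may expel the aryloxide, opening ring C and leading to over-reduction.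
- *Fallback (known chemistry only):* it sets out from 4 and 6 and returns at 14. Kosugi–Migita–Stille coupling of 4 with tributyl(1-ethoxyvinyl)stannane under PdCl2(PPh3)2 should give 6-(1-ethoxyethenyl)-2,4-bis(3-methylbut-2-enyl)benzene-1,3-diol F1. Dilute aqueous acid converts F1 into 1-[2,4-dihydroxy-3,5-bis(3-methylbut-2-enyl)phenyl]ethanone F2. MOMCl and K2CO3 in acetone alkylate only the non-chelated hydroxyl, giving 1-[2-hydroxy-4-(methoxymethoxy)-3,5-bis(3-methylbut-2-enyl)phenyl]ethanone F3. Claisen–Schmidt condensation of F3 with 6 (KOH, EtOH) gives the chalcone (E)-3-[2,4-bis(methoxymethoxy)phenyl]-1-[2-hydroxy-4-(methoxymethoxy)-3,5-bis(3-methylbut-2-enyl)phenyl]prop-2-en-1-one F4. Oxa-Michael closure (NaOAc, EtOH, reflux) gives the racemic flavanone rac-2-[2,4-bis(methoxymethoxy)phenyl]-7-(methoxymethoxy)-6,8-bis(3-methylbut-2-enyl)-2,3-dihydro-4H-chromen-4-one F5. Kinetic resolution of F5 by asymmetric transfer hydrogenation with RhCl(Cp*)[(R,R)-TsDPEN] in HCO2H–Et3N and EtOAc, stopped near half conversion, should consume the 2R ketone as the cis alcohol (2R,4R)-2-[2,4-bis(methoxymethoxy)phenyl]-7-(methoxymethoxy)-6,8-bis(3-methylbut-2-enyl)chroman-4-ol F6 and leave 14. This catalyst class does not reduce isolated alkenes. The price is at most half of the material and a ring C that no longer comes from the carbonylation.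

**Step 6 (key step).**
- *What may go wrong:* direct coupling without CO insertion, followed by closure to a benzofuran. Capture of the aroylpalladium intermediate by diethylamine. 5-exo closure. Slow oxidative addition to the electron-rich bis-phenoxide. Slow amine addition to an ynone that is deactivated by the para phenoxide.
- *Fallback:* it sets out from 4 and returns at 11, and separates bond formation from ring closure. Acetylation of both phenols (Ac2O, pyridine) gives 4-iodo-2,6-bis(3-methylbut-2-enyl)-1,3-phenylene diacetate F7. Carbonylative Sonogashira coupling of F7 with 7 and 8 under a tertiary amine (PdCl2(PPh3)2, Et3N, CO 1 bar, THF, rt) gives the isolable ynone 4-{3-[2,4-bis(methoxymethoxy)phenyl]prop-2-ynoyl}-2,6-bis(3-methylbut-2-enyl)-1,3-phenylene diacetate F8. Separate treatment of F8 with Et2NH in EtOH removes the acetates by aminolysis and closes ring C through the enaminone to 11.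

**Step 2.**
- *What may go wrong:* when the ether remote from iodine rearranges first to the carbon between the oxygens, the second ether must pass through ipso attack at the iodine-bearing carbon, where loss of iodine can compete with the Cope shift. At this temperature the o-allylphenols may also cyclise to dihydrobenzofurans.
- *Fallback:* it sets out from 1 and returns at 4 in one operation. The disodium phenoxide of 1 (NaH, toluene) is C-alkylated with prenyl bromide, a phenoxide ortho-alkylation in a non-polar medium that is shorter but less selective. Steps 1 to 3 are bypassed and no new compound arises (F0).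

**Step 9.**
- *What may go wrong:* acid-promoted addition of the C7 hydroxyl to a neighbouring prenyl alkene (chroman formation), and acid-catalysed opening and reclosure of ring C with erosion of enantiopurity once the ring-B donors are unveiled.
- *Fallback:* it sets out from 11 and returns at 15, and keeps acid away from the stereocentre. The two MOM ethers are removed at the flavone stage (HCl, MeOH), where there is no stereocentre and the C7 hydroxyl is a poor nucleophile, giving 2-(2,4-dihydroxyphenyl)-7-hydroxy-6,8-bis(3-methylbut-2-enyl)-4H-chromen-4-one F9. Silylation of all three phenols (TBSCl, imidazole, DMF) gives 2-[2,4-bis(tert-butyldimethylsilyloxy)phenyl]-7-(tert-butyldimethylsilyloxy)-6,8-bis(3-methylbut-2-enyl)-4H-chromen-4-one F10. The reduction of step 8 applied to F10 gives (2S)-2-[2,4-bis(tert-butyldimethylsilyloxy)phenyl]-7-(tert-butyldimethylsilyloxy)-6,8-bis(3-methylbut-2-enyl)-2,3-dihydro-4H-chromen-4-one F11, which has the same structure as A1. Fluoride buffered with acetic acid (Bu4NF, AcOH, THF, 0 °C) frees 15.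

## Further compounds

F1 | step 8 | 6-(1-ethoxyethenyl)-2,4-bis(3-methylbut-2-enyl)benzene-1,3-diol | CCOC(=C)c1cc(CC=C(C)C)c(O)c(CC=C(C)C)c1O
F2 | step 8 | 1-[2,4-dihydroxy-3,5-bis(3-methylbut-2-enyl)phenyl]ethanone | CC(=O)c1cc(CC=C(C)C)c(O)c(CC=C(C)C)c1O
F3 | step 8 | 1-[2-hydroxy-4-(methoxymethoxy)-3,5-bis(3-methylbut-2-enyl)phenyl]ethanone | CC(=O)c1cc(CC=C(C)C)c(OCOC)c(CC=C(C)C)c1O
F4 | step 8 | (E)-3-[2,4-bis(methoxymethoxy)phenyl]-1-[2-hydroxy-4-(methoxymethoxy)-3,5-bis(3-methylbut-2-enyl)phenyl]prop-2-en-1-one | COCOc1ccc(/C=C/C(=O)c2cc(CC=C(C)C)c(OCOC)c(CC=C(C)C)c2O)c(OCOC)c1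
F5 | step 8 | rac-2-[2,4-bis(methoxymethoxy)phenyl]-7-(methoxymethoxy)-6,8-bis(3-methylbut-2-enyl)-2,3-dihydro-4H-chromen-4-one | CC(C)=CCc1cc2c(c(CC=C(C)C)c1OCOC)OC(c1ccc(OCOC)cc1OCOC)CC2=O
F6 | step 8 | (2R,4R)-2-[2,4-bis(methoxymethoxy)phenyl]-7-(methoxymethoxy)-6,8-bis(3-methylbut-2-enyl)chroman-4-ol | CC(C)=CCc1cc2c(c(CC=C(C)C)c1OCOC)O[C@@H](c1ccc(OCOC)cc1OCOC)C[C@H]2O
F7 | step 6 | 4-iodo-2,6-bis(3-methylbut-2-enyl)-1,3-phenylene diacetate | CC(=O)Oc1c(I)cc(CC=C(C)C)c(OC(C)=O)c1CC=C(C)C
F8 | step 6 | 4-{3-[2,4-bis(methoxymethoxy)phenyl]prop-2-ynoyl}-2,6-bis(3-methylbut-2-enyl)-1,3-phenylene diacetate | CC(=O)Oc1c(C(=O)C#Cc2ccc(OCOC)cc2OCOC)cc(CC=C(C)C)c(OC(C)=O)c1CC=C(C)C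
F0 | step 2 | none | none
F9 | step 9 | 2-(2,4-dihydroxyphenyl)-7-hydroxy-6,8-bis(3-methylbut-2-enyl)-4H-chromen-4-one | CC(C)=CCc1cc2c(c(CC=C(C)C)c1O)oc(-c1ccc(O)cc1O)cc2=O
F10 | step 9 | 2-[2,4-bis(tert-butyldimethylsilyloxy)phenyl]-7-(tert-butyldimethylsilyloxy)-6,8-bis(3-methylbut-2-enyl)-4H-chromen-4-one | CC(C)=CCc1cc2c(c(CC=C(C)C)c1O[Si](C)(C)C(C)(C)C)oc(-c1ccc(O[Si](C)(C)C(C)(C)C)cc1O[Si](C)(C)C(C)(C)C)cc2=O
F11 | step 9 | (2S)-2-[2,4-bis(tert-butyldimethylsilyloxy)phenyl]-7-(tert-butyldimethylsilyloxy)-6,8-bis(3-methylbut-2-enyl)-2,3-dihydro-4H-chromen-4-one | CC(C)=CCc1cc2c(c(CC=C(C)C)c1O[Si](C)(C)C(C)(C)C)O[C@H](c1ccc(O[Si](C)(C)C(C)(C)C)cc1O[Si](C)(C)C(C)(C)C)CC2=O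
A1 | alternative 1 | (2S)-2-[2,4-bis(tert-butyldimethylsilyloxy)phenyl]-7-(tert-butyldimethylsilyloxy)-6,8-bis(3-methylbut-2-enyl)-2,3-dihydro-4H-chromen-4-one | CC(C)=CCc1cc2c(c(CC=C(C)C)c1O[Si](C)(C)C(C)(C)C)O[C@H](c1ccc(O[Si](C)(C)C(C)(C)C)cc1O[Si](C)(C)C(C)(C)C)CC2=O
A2 | alternative 1 | 2-[2,4-bis(tert-butyldimethylsilyloxy)phenyl]-7-(tert-butyldimethylsilyloxy)-4-methylidene-6,8-bis(3-methylbut-2-enyl)-4H-1,3-benzodioxine (racemic at the acetal carbon) | C=C1OC(c2ccc(O[Si](C)(C)C(C)(C)C)cc2O[Si](C)(C)C(C)(C)C)Oc2c(CC=C(C)C)c(O[Si](C)(C)C(C)(C)C)c(CC=C(C)C)cc21
A3 | alternative 2 | (2S)-2-[2,4-bis(methoxymethoxy)phenyl]-6,8-bis(3-methylbut-2-enyl)-2,3,5,6-tetrahydro-4H-chromene-4,7(8H)-dione (mixture at C6 and C8) | CC(C)=CCC1CC2=C(O[C@H](c3ccc(OCOC)cc3OCOC)CC2=O)C(CC=C(C)C)C1=O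
A4 | alternative 2 | 2,4-bis(3-methylbut-2-enyl)cyclohexane-1,3-dione | O=C1CCC(CC=C(C)C)C(=O)C1CC=C(C)C
A5 | alternative 2 | (3S)-3-[2,4-bis(methoxymethoxy)phenyl]-N-methoxy-N-methyl-3-(triethylsilyloxy)propanamide | CON(C)C(=O)C[C@H](O[Si](CC)(CC)CC)c1ccc(OCOC)cc1OCOC
A6 | alternative 3 | (2S,4S)-2-[2,4-bis(tert-butyldimethylsilyloxy)phenyl]-7-(tert-butyldimethylsilyloxy)-4-methoxy-6,8-bis(3-methylbut-2-enyl)chromane | CC(C)=CCc1cc2c(c(CC=C(C)C)c1O[Si](C)(C)C(C)(C)C)O[C@H](c1ccc(O[Si](C)(C)C(C)(C)C)cc1O[Si](C)(C)C(C)(C)C)C[C@@H]2OC
A7 | alternative 3 | 4-(tert-butyldimethylsilyloxy)-2-hydroxy-3,5-bis(3-methylbut-2-enyl)benzaldehyde | CC(C)=CCc1cc(C=O)c(O)c(CC=C(C)C)c1O[Si](C)(C)C(C)(C)C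
A8 | alternative 3 | 1-ethenyl-2,4-bis(tert-butyldimethylsilyloxy)benzene | C=Cc1ccc(O[Si](C)(C)C(C)(C)C)cc1O[Si](C)(C)C(C)(C)C
A9 | alternative 3 | trimethyl orthoformate | COC(OC)OC
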